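**Strategy.** The naphthalene is cut across ring B: the C1–C2–C3–C4 unit (aryl, methyl, methyl, H) is viewed as a four-carbon diene fused onto the C4a–C8a bond of the oxygenated ring A (C6–O, C7–OMe), which serves as an aryne. One operation joins a fully substituted 2-pyrone to that aryne, forms C4–C4a and C1–C8a, expels CO2 and delivers ring B aromatic. Since ring A is unsymmetrical, a removable SiEt3 group at C5 orients the addition. The precursor is an aryl triflate flanked by SiMe3 (fluoride trigger) and SiEt3 (steering group), with the C6 oxygen masked as a benzyl ether.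

Key step: step 6

Remark: positions are numbered as in the 1-arylnaphthalene (C1 aryl, C2/C3 methyl, C6 OH, C7 OMe). The target is achiral; 15 and 18 are racemic or isomeric mixtures whose stereo elements vanish on aromatisation. Compounds 1, 13 and 14 are taken as purchasable.

Three design choices keep the precursor synthesis short.
- The carbamate is the N-isopropyl type, because it is cleaved by a mild E1cB pathway that needs no attack at a carbonyl shielded by two ortho silyl groups.
- The sequence starts from commercial O-benzylisovanillin, so no separate benzylation is needed.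
- Both silyl groups are introduced in one flask under a single N-silyl protection: the N-silyl carbamate formed at the outset is carried through two consecutive lithiation–silylation cycles and unmasked only in the final work-up.

**Step 1**
Reactants: 1 3-(benzyloxy)-4-methoxybenzaldehyde
Product: 3 3-(benzyloxy)-4-methoxyphenol, via aryl formate 2 (not isolated)
Conditions: mCPBA, CH2Cl2, 0 → 25 °C; aq NaHCO3 wash; then K2CO3 (cat.), MeOH, 25 °C
Reagents that add atoms: mCPBA (3-chloroperoxybenzoic acid), OOC(=O)c1cccc(Cl)c1
Why: Dakin-type Baeyer–Villiger oxidation of the electron-rich aldehyde should proceed with aryl migration to formate 2, whose methanolysis frees the phenol while the benzyl and methyl ethers are inert to peracid and mild base.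

**Step 2**
Reactants: 3 3-(benzyloxy)-4-methoxyphenol
Product: 4 3-(benzyloxy)-4-methoxyphenyl N-isopropylcarbamate
Conditions: i-PrNCO, Et3N (cat.), CH2Cl2, 25 °C
Reagents that add atoms: isopropyl isocyanate, CC(C)N=C=O
Why: Amine-catalysed addition of the phenol to the isocyanate (carbamoylation) should give the secondary carbamate, which later directs the lithiations and is removable under mild E1cB conditions.

**Step 3**
Reactants: 4 3-(benzyloxy)-4-methoxyphenyl N-isopropylcarbamate
Product: 10 3-(benzyloxy)-4-methoxy-2-(triethylsilyl)-6-(trimethylsilyl)phenyl N-isopropylcarbamate, via N-silyl carbamate 5 (not isolated), via C2 aryllithium 6 (not isolated), via N-silyl C2-triethylsilyl carbamate 7 (not isolated), via C6 aryllithium 8 (not isolated), via N-silyl disilyl carbamate 9 (not isolated)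
Conditions: TBSOTf, TMEDA, Et2O, 0 → 25 °C; n-BuLi (2.2 equiv), TMEDA, −78 °C; Et3SiCl (1.0 equiv), −78 → 0 °C; recool, n-BuLi (1.3 equiv), TMEDA, −78 °C; Me3SiCl (excess), −78 → 25 °C; aq NaHSO4 work-up
Reagents that add atoms: chlorotriethylsilane, CC[Si](Cl)(CC)CC; chlorotrimethylsilane, C[Si](C)(C)Cl
Why: In this telescoped double directed ortho-metalation, in situ N-silylation blocks N–H deprotonation and the robust N–SiMe2t-Bu group survives both chlorosilane quenches, so n-BuLi/TMEDA should first metalate the most acidic site C2 between the carbamate and benzyloxy oxygens (trapped by one equivalent of Et3SiCl, so that none is left to compete later) and then, with C2 blocked, the only remaining carbamate-ortho position C6 (trapped by Me3SiCl), each at −78 °C where anionic Fries rearrangement and benzylic metalation are slow, before the acidic work-up removes the N-silyl group.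

**Step 4**
Reactants: 10 3-(benzyloxy)-4-methoxy-2-(triethylsilyl)-6-(trimethylsilyl)phenyl N-isopropylcarbamate
Product: 12 3-(benzyloxy)-4-methoxy-2-(triethylsilyl)-6-(trimethylsilyl)phenyl trifluoromethanesulfonate, via disilyl phenol 11 (not isolated)
Conditions: DBU, Et2NH, MeCN, 40 °C; then PhNTf2, 25 → 40 °C
Reagents that add atoms: N-phenylbis(trifluoromethanesulfonimide), O=S(=O)(N(c1ccccc1)S(=O)(=O)C(F)(F)F)C(F)(F)F
Why: E1cB carbamate cleavage (DBU removes N–H, the hindered phenoxide leaves, Et2NH scavenges the isocyanate as a urea) followed by O-sulfonylation of the phenoxide with PhNTf2 should give the triflate without nucleophilic attack at the shielded carbonyl and without acid that could cleave the C–Si bonds.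

**Step 5**
Reactants: 13 1-(3,4,5-trimethoxyphenyl)propan-1-one; 14 ethyl but-2-ynoate
Product: 16 4,5-dimethyl-6-(3,4,5-trimethoxyphenyl)-2H-pyran-2-one, via Michael adduct 15 (not isolated)
Conditions: t-BuOK, THF, 0 → 25 °C, then 50 °C; AcOH quench
Reagents that add atoms: none
Why: In this tandem Michael addition–lactonisation the potassium enolate of 13 should add through carbon to the β-carbon of the ynoate, and the enolate oxygen of the resulting δ-keto enoate 15 (its alkene geometry equilibrating through the dienolate) then acylates on the ester with loss of ethoxide, the classical alkoxide-mediated route from ketones and alkynoates to 2-pyrones.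

**Step 6**
Reactants: 12 3-(benzyloxy)-4-methoxy-2-(triethylsilyl)-6-(trimethylsilyl)phenyl trifluoromethanesulfonate; 16 4,5-dimethyl-6-(3,4,5-trimethoxyphenyl)-2H-pyran-2-one
Product: 19 6-(benzyloxy)-7-methoxy-2,3-dimethyl-5-(triethylsilyl)-1-(3,4,5-trimethoxyphenyl)naphthalene, via aryne 17 (not isolated), via bridged lactone 18 (not isolated)
Conditions: CsF (3 equiv), 16 (1.5 equiv), MeCN, 25 → 60 °C
Reagents that add atoms: none
Why: Fluoride should attack the exposed SiMe3 group of 12 in preference to the bulkier SiEt3 group wedged between OTf and OBn, and the resulting aryl anion expels triflate to give aryne 17 (fluoride-induced 1,2-elimination). The aryne then engages the pyrone diene (C3 to C6) in an intermolecular [4+2] cycloaddition that closes six-membered ring B by forming C4–C4a and C1–C8a, and the bridged lactone 18 loses CO2 in a retro-Diels–Alder step to give the naphthalene directly. The closest known reaction type is the aryne/2-pyrone Diels–Alder–decarboxylation synthesis of naphthalenes, combined with the orientation effect of a 3-silyl group established for aryne additions of nucleophiles and 2-substituted furans. No stereocentre has to be controlled, since the two bridgehead centres of 18 disappear with CO2. The selectivity needed is regiochemical: the electropositive silyl group distorts the aryne so that the carbon next to it (future C4a) is the more electrophilic terminus and pairs with the more nucleophilic, unsubstituted pyrone C3 (the far end of the dienol ether O1–C6=C5–C4=C3), while the aryl-bearing pyrone C6 is kept away from SiEt3, so electronic and steric effects should act in the same direction. The benzyl ether, the methyl ethers and the C–SiEt3 bond are expected to tolerate CsF in MeCN.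

**Step 7**
Reactants: 19 6-(benzyloxy)-7-methoxy-2,3-dimethyl-5-(triethylsilyl)-1-(3,4,5-trimethoxyphenyl)naphthalene
Product: 20 6-(benzyloxy)-7-methoxy-2,3-dimethyl-1-(3,4,5-trimethoxyphenyl)naphthalene
Conditions: TFA, CH2Cl2, 0 → 25 °C
Reagents that add atoms: none
Why: Acid-mediated ipso-protodesilylation (electrophilic aromatic substitution at the silicon-bearing carbon) should be easy because C5 is an α-naphthyl position ortho to the benzyloxy group and strained against the peri C4–H, and aryl benzyl and methyl ethers tolerate brief exposure to dilute TFA.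

**Step 8**
Reactants: 20 6-(benzyloxy)-7-methoxy-2,3-dimethyl-1-(3,4,5-trimethoxyphenyl)naphthalene
Product: 21 7-methoxy-2,3-dimethyl-1-(3,4,5-trimethoxyphenyl)naphthalen-6-ol (CNP0280611.0)
Conditions: H2 (1 atm), 10% Pd/C, EtOAc/MeOH, 25 °C
Reagents that add atoms: none
Why: Catalytic hydrogenolysis of the benzyl aryl ether should cleave only the benzylic C–O bond, leaving the naphthalene, the methyl ethers and the ring methyl groups untouched at ambient pressure.

**Compound list**
1 | 3-(benzyloxy)-4-methoxybenzaldehyde (O-benzylisovanillin) | COc1ccc(C=O)cc1OCc1ccccc1 | starting material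
2 | 3-(benzyloxy)-4-methoxyphenyl formate | COc1ccc(OC=O)cc1OCc1ccccc1 | intermediate (not isolated)
3 | 3-(benzyloxy)-4-methoxyphenol | COc1ccc(O)cc1OCc1ccccc1 | intermediate
4 | 3-(benzyloxy)-4-methoxyphenyl N-isopropylcarbamate | COc1ccc(OC(=O)NC(C)C)cc1OCc1ccccc1 | intermediate
5 | 3-(benzyloxy)-4-methoxyphenyl N-(tert-butyldimethylsilyl)-N-isopropylcarbamate | COc1ccc(OC(=O)N(C(C)C)[Si](C)(C)C(C)(C)C)cc1OCc1ccccc1 | intermediate (not isolated)
6 | 2-lithio derivative of 5 (lithium between the carbamate and benzyloxy carbons) | COc1ccc(OC(=O)N(C(C)C)[Si](C)(C)C(C)(C)C)c([Li])c1OCc1ccccc1 | intermediate (not isolated)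
7 | 3-(benzyloxy)-4-methoxy-2-(triethylsilyl)phenyl N-(tert-butyldimethylsilyl)-N-isopropylcarbamate | COc1ccc(OC(=O)N(C(C)C)[Si](C)(C)C(C)(C)C)c([Si](CC)(CC)CC)c1OCc1ccccc1 | intermediate (not isolated)
8 | 6-lithio derivative of 7 | COc1cc([Li])c(OC(=O)N(C(C)C)[Si](C)(C)C(C)(C)C)c([Si](CC)(CC)CC)c1OCc1ccccc1 | intermediate (not isolated)
9 | 3-(benzyloxy)-4-methoxy-2-(triethylsilyl)-6-(trimethylsilyl)phenyl N-(tert-butyldimethylsilyl)-N-isopropylcarbamate | COc1cc([Si](C)(C)C)c(OC(=O)N(C(C)C)[Si](C)(C)C(C)(C)C)c([Si](CC)(CC)CC)c1OCc1ccccc1 | intermediate (not isolated)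
10 | 3-(benzyloxy)-4-methoxy-2-(triethylsilyl)-6-(trimethylsilyl)phenyl N-isopropylcarbamate | COc1cc([Si](C)(C)C)c(OC(=O)NC(C)C)c([Si](CC)(CC)CC)c1OCc1ccccc1 | intermediate
11 | 3-(benzyloxy)-4-methoxy-2-(triethylsilyl)-6-(trimethylsilyl)phenol (present as its DBU-H phenoxide) | COc1cc([Si](C)(C)C)c(O)c([Si](CC)(CC)CC)c1OCc1ccccc1 | intermediate (not isolated)
12 | 3-(benzyloxy)-4-methoxy-2-(triethylsilyl)-6-(trimethylsilyl)phenyl trifluoromethanesulfonate | COc1cc([Si](C)(C)C)c(OS(=O)(=O)C(F)(F)F)c([Si](CC)(CC)CC)c1OCc1ccccc1 | intermediate (key-step precursor)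
13 | 1-(3,4,5-trimethoxyphenyl)propan-1-one | CCC(=O)c1cc(OC)c(OC)c(OC)c1 | starting material
14 | ethyl but-2-ynoate | CC#CC(=O)OCC | starting material
15 | ethyl 3,4-dimethyl-5-oxo-5-(3,4,5-trimethoxyphenyl)pent-2-enoate (racemic, E/Z mixture) | CCOC(=O)C=C(C)C(C)C(=O)c1cc(OC)c(OC)c(OC)c1 | intermediate (not isolated)
16 | 4,5-dimethyl-6-(3,4,5-trimethoxyphenyl)-2H-pyran-2-one | O=c1cc(C)c(C)c(-c2cc(OC)c(OC)c(OC)c2)o1 | intermediate (key-step precursor)
17 | 4-(benzyloxy)-5-methoxy-3-(triethylsilyl)benzyne (1,2-didehydrobenzene; the aryne bond is the future C4a–C8a bond) | COC1=CC#CC([Si](CC)(CC)CC)=C1OCc1ccccc1 | intermediate (not isolated)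
18 | CO2-bridged 1,4-dihydronaphthalene cycloadduct (lactone bridge from C1 oxygen to C4 carbonyl carbon; racemic) | O=C1OC2(c3cc(OC)c(OC)c(OC)c3)C(C)=C(C)C1c1c([Si](CC)(CC)CC)c(OCc3ccccc3)c(OC)cc12 | intermediate (not isolated)
19 | 6-(benzyloxy)-7-methoxy-2,3-dimethyl-5-(triethylsilyl)-1-(3,4,5-trimethoxyphenyl)naphthalene | COc1cc2c(-c3cc(OC)c(OC)c(OC)c3)c(C)c(C)cc2c([Si](CC)(CC)CC)c1OCc1ccccc1 | intermediate (key-step product)
20 | 6-(benzyloxy)-7-methoxy-2,3-dimethyl-1-(3,4,5-trimethoxyphenyl)naphthalene | COc1cc2c(-c3cc(OC)c(OC)c(OC)c3)c(C)c(C)cc2cc1OCc1ccccc1 | intermediate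
21 | 7-methoxy-2,3-dimethyl-1-(3,4,5-trimethoxyphenyl)naphthalen-6-ol (= 3-methoxy-6,7-dimethyl-5-(3,4,5-trimethoxyphenyl)naphthalen-2-ol) | COc1cc2c(-c3cc(OC)c(OC)c(OC)c3)c(C)c(C)cc2cc1O | target

**Step count.** Total: 8 steps. Longest linear sequence: 7 steps (steps 1–4, then 6, 7, 8); the pyrone branch is one step (step 5).

**Steps most likely to fail**

1. Step 6. The orientation of the cycloaddition may erode, or the pyrone may be too slow a diene so that the aryne is consumed by side reactions before it is trapped. The fallback sets out from 12 and returns at 19. Pd-catalysed C2–H arylation of purchasable 3,4-dimethylfuran with 5-bromo-1,2,3-trimethoxybenzene (Pd(OAc)2, KOAc, DMA, 130 °C) would give 3,4-dimethyl-2-(3,4,5-trimethoxyphenyl)furan F1. Aryne 17, generated from 12 with CsF in MeCN, would add this much more reactive diene with the orientation established for 3-silylarynes and 2-substituted furans, giving 6-(benzyloxy)-7-methoxy-2,3-dimethyl-5-(triethylsilyl)-1-(3,4,5-trimethoxyphenyl)-1,4-dihydro-1,4-epoxynaphthalene F2. Deoxygenative aromatisation with pre-formed low-valent titanium (TiCl4, Zn, THF, reflux) would then give 19.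

2. Step 3. The second lithiation, next to a carbamate already flanked by SiEt3, is slower than the first, so benzylic deprotonation of the benzyl ether or anionic Fries migration may compete; in the telescoped mode, incomplete trapping in the first cycle could also scramble the two silyl groups. The fallback sets out from 3 and returns at 10, replacing the slow deprotonation by a fast halogen–metal exchange. Phenol 3 would be brominated para to the benzyloxy group (NBS, MeCN, 0 °C) to 5-(benzyloxy)-2-bromo-4-methoxyphenol F3 and O-silylated (HMDS, THF, 60 °C) to [5-(benzyloxy)-2-bromo-4-methoxyphenoxy]trimethylsilane F4. n-BuLi (THF, −78 °C) would give the aryllithium [5-(benzyloxy)-2-lithio-4-methoxyphenoxy]trimethylsilane F5, whose 1,3 O-to-C silyl shift (retro-Brook) and protonation give 5-(benzyloxy)-4-methoxy-2-(trimethylsilyl)phenol F6. Carbamoylation (i-PrNCO, Et3N) would give 5-(benzyloxy)-4-methoxy-2-(trimethylsilyl)phenyl N-isopropylcarbamate F7. Only the fast, doubly activated metalation then remains: TBSOTf/TMEDA gives the N-(tert-butyldimethylsilyl) carbamate F8, and n-BuLi/TMEDA at −78 °C gives its 6-lithio derivative F9 at the site between the two oxygens. Et3SiCl would convert this into 9, and acidic work-up gives 10.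

3. Step 5. The alkoxide may isomerise or oligomerise the ynoate, or the ketone may self-condense, so that conversion to the pyrone stalls. The fallback sets out from 14 and returns at 16 by a stepwise, regiodefined pyrone construction. Hydroiodination of 14 (NaI, AcOH, 110 °C) would give ethyl (Z)-3-iodobut-2-enoate F10. Sonogashira coupling with purchasable 5-ethynyl-1,2,3-trimethoxybenzene (PdCl2(PPh3)2, CuI, Et3N, THF) would give ethyl (Z)-3-methyl-5-(3,4,5-trimethoxyphenyl)pent-2-en-4-ynoate F11. 6-endo iodolactonisation (I2, CH2Cl2, 25 °C) would give 5-iodo-4-methyl-6-(3,4,5-trimethoxyphenyl)-2H-pyran-2-one F12, and Stille methylation (Me4Sn, PdCl2(PPh3)2, CuI, DMF, 80 °C) would give 16.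

**Further compounds**
F1 | step 6 | 3,4-dimethyl-2-(3,4,5-trimethoxyphenyl)furan | Cc1coc(-c2cc(OC)c(OC)c(OC)c2)c1C
F2 | step 6 | 6-(benzyloxy)-7-methoxy-2,3-dimethyl-5-(triethylsilyl)-1-(3,4,5-trimethoxyphenyl)-1,4-dihydro-1,4-epoxynaphthalene (racemic) | COc1cc2c(c([Si](CC)(CC)CC)c1OCc1ccccc1)C1OC2(c2cc(OC)c(OC)c(OC)c2)C(C)=C1C
F3 | step 3 | 5-(benzyloxy)-2-bromo-4-methoxyphenol | COc1cc(Br)c(O)cc1OCc1ccccc1
F4 | step 3 | [5-(benzyloxy)-2-bromo-4-methoxyphenoxy]trimethylsilane | COc1cc(Br)c(O[Si](C)(C)C)cc1OCc1ccccc1
F5 | step 3 | [5-(benzyloxy)-2-lithio-4-methoxyphenoxy]trimethylsilane | COc1cc([Li])c(O[Si](C)(C)C)cc1OCc1ccccc1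
F6 | step 3 | 5-(benzyloxy)-4-methoxy-2-(trimethylsilyl)phenol | COc1cc([Si](C)(C)C)c(O)cc1OCc1ccccc1
F7 | step 3 | 5-(benzyloxy)-4-methoxy-2-(trimethylsilyl)phenyl N-isopropylcarbamate | COc1cc([Si](C)(C)C)c(OC(=O)NC(C)C)cc1OCc1ccccc1
F8 | step 3 | 5-(benzyloxy)-4-methoxy-2-(trimethylsilyl)phenyl N-(tert-butyldimethylsilyl)-N-isopropylcarbamate | COc1cc([Si](C)(C)C)c(OC(=O)N(C(C)C)[Si](C)(C)C(C)(C)C)cc1OCc1ccccc1
F9 | step 3 | 6-lithio derivative of F8 (lithium between the carbamate and benzyloxy carbons) | COc1cc([Si](C)(C)C)c(OC(=O)N(C(C)C)[Si](C)(C)C(C)(C)C)c([Li])c1OCc1ccccc1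
F10 | step 5 | ethyl (Z)-3-iodobut-2-enoate | CCOC(=O)/C=C(\I)C
F11 | step 5 | ethyl (Z)-3-methyl-5-(3,4,5-trimethoxyphenyl)pent-2-en-4-ynoate | CCOC(=O)/C=C(\C#Cc1cc(OC)c(OC)c(OC)c1)C
F12 | step 5 | 5-iodo-4-methyl-6-(3,4,5-trimethoxyphenyl)-2H-pyran-2-one | O=c1cc(C)c(I)c(-c2cc(OC)c(OC)c(OC)c2)o1
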